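The oxolane is opened at the O1–C2 bond (O1 = ring oxygen; C2 = ring carbon carrying the benzylic carbinol C1′). O1 on C2 and the hydroxyl on C1′ sit anti on adjacent carbons, the signature of anti opening of an (E)-epoxide, and the chain O1–C5–C4–C3 makes O1 a bishomoallylic oxygen of a C2=C1′ styrene. The key step turns the acyclic, O-silylated (E)-ene-diol 6 into the target in one operation: catalyst-controlled Shi epoxidation of C2=C1′, then fluoride-triggered desilylation and 5-exo-tet closure of the C5 alkoxide on C2. This sets C1′, C2 and the all-cis ring. Compound 6 arises in three steps by allylic borylation, asymmetric anti-cinnamylboration and cross-metathesis.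

Key step: step 4

Atom labels used throughout: O1 = ring oxygen; C2 = ring carbon bearing the carbinol side chain; C3 = ring carbon bearing the 4-methoxyphenyl group; C4 = ring carbinol carbon; C5 = ring CH2; C1′ = exocyclic benzylic carbinol carbon.

Assumption: the sense of induction of the phosphoric acid in step 2 is taken from the known behaviour of this catalyst class with other aldehydes ((R)-acid, allyl transfer to the Re face); should aldehyde 3 respond in the opposite sense, the (R)-acid is used instead.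

Step 1
Reactants: 1 (E)-3-(4-methoxyphenyl)prop-2-en-1-ol (4-methoxycinnamyl alcohol)
Product: 2 2-[(E)-3-(4-methoxyphenyl)prop-2-en-1-yl]-4,4,5,5-tetramethyl-1,3,2-dioxaborolane
Conditions: Pd(MeCN)4(BF4)2 (5 mol %), B2pin2 (1.2 equiv), DMSO/MeOH 1:1, 50 °C
Reagents that add atoms: bis(pinacolato)diboron, CC1(C)OB(OC1(C)C)B1OC(C)(C)C(C)(C)O1
Why: Palladium-catalysed borylation of a free allylic alcohol; the activated alcohol ionises to a (π-allyl)palladium intermediate, and boryl transfer at the unhindered terminus should give the linear (E)-allylboronate; no stereocenter is formed.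

Step 2
Reactants: 2 2-[(E)-3-(4-methoxyphenyl)prop-2-en-1-yl]-4,4,5,5-tetramethyl-1,3,2-dioxaborolane; 3 2-[(tert-butyldimethylsilyl)oxy]acetaldehyde
Product: 4 (2S,3R)-1-[(tert-butyldimethylsilyl)oxy]-3-(4-methoxyphenyl)pent-4-en-2-ol
Conditions: (S)-TRIP [(S)-3,3′-bis(2,4,6-triisopropylphenyl)-1,1′-binaphthyl-2,2′-diyl hydrogen phosphate] (5 mol %), 4 Å MS, toluene, −30 °C; aq. NaHCO3 work-up
Reagents that add atoms: none
Why: Chiral phosphoric acid-catalysed allylboration; the closed six-membered chair transition state translates the (E)-geometry of 2 into the anti C2/C3 relationship, and the catalyst, hydrogen-bonded to the boronate oxygen and the formyl hydrogen, should direct attack to the Si face of 3, setting (2S,3R).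

Step 3
Reactants: 4 (2S,3R)-1-[(tert-butyldimethylsilyl)oxy]-3-(4-methoxyphenyl)pent-4-en-2-ol; 5 4-ethenyl-1,2-dimethoxybenzene (3,4-dimethoxystyrene)
Product: 6 (2S,3R,4E)-1-[(tert-butyldimethylsilyl)oxy]-5-(3,4-dimethoxyphenyl)-3-(4-methoxyphenyl)pent-4-en-2-ol
Conditions: second-generation Hoveyda–Grubbs catalyst RuCl2(H2IMes)(=CH-C6H4-2-OiPr) (5 mol %), 5 (3 equiv), 1,4-benzoquinone (10 mol %), CH2Cl2, 40 °C
Reagents that add atoms: none
Why: Olefin cross-metathesis of the allylically branched terminal alkene of 4 with styrene 5; secondary metathesis and the bulk at C3 should give the (E)-styrene, benzoquinone suppresses double-bond migration, and the two stereocenters are not touched.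

Step 4
Reactants: 6 (2S,3R,4E)-1-[(tert-butyldimethylsilyl)oxy]-5-(3,4-dimethoxyphenyl)-3-(4-methoxyphenyl)pent-4-en-2-ol
Product: 9 (3S,4R,5S)-5-[(R)-(3,4-dimethoxyphenyl)(hydroxy)methyl]-4-(4-methoxyphenyl)oxolan-3-ol (target), via epoxide silyl ether 7 (not isolated), via epoxy diol alkoxide 8 (not isolated)
Conditions: a) D-fructose-derived Shi ketone (1,2:4,5-di-O-isopropylidene-β-D-erythro-2,3-hexodiulo-2,6-pyranose, 30 mol %), Oxone (2KHSO5·KHSO4·K2SO4), K2CO3, Bu4NHSO4, MeCN/DMM/aq. Na2B4O7–Na2EDTA (pH ≈ 10.5), 0 °C; extractive work-up, no chromatography; b) Bu4NF, THF, 0 °C to rt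
Reagents that add atoms: potassium peroxymonosulfate (active component of Oxone), [K+].[O-]S(=O)(=O)OO
Why: The dioxirane formed from the D-fructose-derived ketone transfers oxygen to the only alkene of 6 through the spiro transition state that gives (R,R)-epoxides from (E)-aryl alkenes, so the catalyst rather than the substrate fixes C1′ and C2 in 7; fluoride then unmasks the C5 oxygen as its alkoxide 8, which opens the epoxide at C2 by SN2 attack, forming the O1–C2 bond with inversion at C2 and leaving the C1′ oxygen as the carbinol with retention. The closest known reaction type is the asymmetric epoxidation/base-mediated epoxy-alcohol cyclisation used to make 2-(1-hydroxyalkyl)tetrahydrofurans. The oxolane (O1, C5, C4, C3, C2) closes in the 5-exo-tet mode. C1′ (R) is set by the catalyst-controlled face of oxygen transfer and C2 (S) by the same face followed by stereospecific inversion, so the contra-thermodynamic all-cis C2/C3/C4 array follows from the epoxide configuration and the C3/C4 centres made in step 2. The step needs attack at C2 and not at the benzylic C1′ (6-endo by O5, 5-endo by O4); this should be secured by keeping O5 silylated during the aqueous oxidation, by the basic aprotic closure that avoids benzylic ionisation, and by the exo preference of alkoxide openings, while the C4 alkoxide could only close a four-membered ring at C2.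

Compound list
1 | (E)-3-(4-methoxyphenyl)prop-2-en-1-ol | COc1ccc(/C=C/CO)cc1 | starting material
2 | 2-[(E)-3-(4-methoxyphenyl)prop-2-en-1-yl]-4,4,5,5-tetramethyl-1,3,2-dioxaborolane | COc1ccc(/C=C/CB2OC(C)(C)C(C)(C)O2)cc1 | intermediate
3 | 2-[(tert-butyldimethylsilyl)oxy]acetaldehyde | CC(C)(C)[Si](C)(C)OCC=O | starting material
4 | (2S,3R)-1-[(tert-butyldimethylsilyl)oxy]-3-(4-methoxyphenyl)pent-4-en-2-ol | COc1ccc([C@@H](C=C)[C@H](O)CO[Si](C)(C)C(C)(C)C)cc1 | intermediate
5 | 4-ethenyl-1,2-dimethoxybenzene | COc1ccc(C=C)cc1OC | starting material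
6 | (2S,3R,4E)-1-[(tert-butyldimethylsilyl)oxy]-5-(3,4-dimethoxyphenyl)-3-(4-methoxyphenyl)pent-4-en-2-ol | COc1ccc([C@@H](/C=C/c2ccc(OC)c(OC)c2)[C@H](O)CO[Si](C)(C)C(C)(C)C)cc1 | intermediate
7 | (2S,3R)-1-[(tert-butyldimethylsilyl)oxy]-3-[(2R,3R)-3-(3,4-dimethoxyphenyl)oxiran-2-yl]-3-(4-methoxyphenyl)propan-2-ol | COc1ccc([C@@H]([C@H]2O[C@@H]2c3ccc(OC)c(OC)c3)[C@H](O)CO[Si](C)(C)C(C)(C)C)cc1 | intermediate
8 | (2S,3R)-3-[(2R,3R)-3-(3,4-dimethoxyphenyl)oxiran-2-yl]-3-(4-methoxyphenyl)propane-1,2-diol, present as its C1 alkoxide | COc1ccc([C@@H]([C@H]2O[C@@H]2c3ccc(OC)c(OC)c3)[C@H](O)CO)cc1 | intermediate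
9 | (3S,4R,5S)-5-[(R)-(3,4-dimethoxyphenyl)(hydroxy)methyl]-4-(4-methoxyphenyl)oxolan-3-ol | COc1ccc([C@H]2[C@@H]([C@H](O)c3ccc(OC)c(OC)c3)OC[C@H]2O)cc1 | target

Total step count: 4. Longest linear sequence: 4 steps (1 → 2 → 4 → 6 → 9).

Steps most likely to fail

Step 4. The electron-rich 3,4-dimethoxyphenyl epoxide may ionise at the benzylic C1′–O bond during the aqueous oxidation or the work-up, so that C1′ is captured by O4 or water before the alkoxide can attack C2. Facial selectivity may also be eroded if catalyst and substrate are mismatched. The fallback carries the aryl ring through the ring closure in an electron-poor form and methylates at the end; it sets out from 4 and returns at 9. Commercial 2-methoxy-4-vinylphenol is acylated (pivaloyl chloride, Et3N, DMAP, CH2Cl2) to 2-methoxy-4-vinylphenyl pivalate F1. Cross-metathesis of 4 with F1 under the conditions of step 3 should give 4-[(1E,3R,4S)-5-[(tert-butyldimethylsilyl)oxy]-4-hydroxy-3-(4-methoxyphenyl)pent-1-en-1-yl]-2-methoxyphenyl pivalate F2. Shi epoxidation as in step 4 should give 4-[(2R,3R)-3-[(1R,2S)-3-[(tert-butyldimethylsilyl)oxy]-2-hydroxy-1-(4-methoxyphenyl)propyl]oxiran-2-yl]-2-methoxyphenyl pivalate F3, whose acyloxy-substituted ring no longer supports a benzylic cation. Bu4NF in THF then closes the oxolane to 4-[(R)-hydroxy[(2S,3R,4S)-4-hydroxy-3-(4-methoxyphenyl)oxolan-2-yl]methyl]-2-methoxyphenyl pivalate F4. Methanolysis (K2CO3, MeOH) gives (3S,4R,5S)-5-[(R)-hydroxy(4-hydroxy-3-methoxyphenyl)methyl]-4-(4-methoxyphenyl)oxolan-3-ol F5, and O-methylation of the phenol (MeI, K2CO3, acetone), which leaves the two secondary alcohols untouched, gives 9.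

Step 2. Enantiofacial and anti/syn selectivity may be poor with the small α-silyloxy aldehyde, through a competing uncatalysed pathway or erosion of the (E)-geometry of 2. The fallback replaces catalyst control by classical resolution; it sets out from 2 and 3 and returns at 4. Uncatalysed allylboration (toluene, rt to 40 °C) should give the anti alcohol as the racemate, that is 4 together with (2R,3S)-1-[(tert-butyldimethylsilyl)oxy]-3-(4-methoxyphenyl)pent-4-en-2-ol F6. Esterification with (S)-2-methoxy-2-phenylacetic acid (DCC, DMAP, CH2Cl2) gives the diastereomeric esters (2S,3R)-1-[(tert-butyldimethylsilyl)oxy]-3-(4-methoxyphenyl)pent-4-en-2-yl (2S)-2-methoxy-2-phenylacetate F7 and (2R,3S)-1-[(tert-butyldimethylsilyl)oxy]-3-(4-methoxyphenyl)pent-4-en-2-yl (2S)-2-methoxy-2-phenylacetate F8, which are separated by chromatography. Methanolysis of F7 (K2CO3, MeOH) gives 4.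

Step 3. Ruthenium hydride species may move the terminal double bond into conjugation with the 4-methoxyphenyl ring, which destroys C3, or the hindered alkene may react too slowly while the styrene homodimerises. The fallback forms the aryl–alkene bond by palladium catalysis instead; it sets out from 4 and returns at 6. A Heck arylation of 4 with 4-iodo-1,2-dimethoxybenzene under ligand-free phase-transfer conditions (Pd(OAc)2, Bu4NCl, NaHCO3, DMF, 60 °C) should give the (E)-styrene 6 directly.

Further compounds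
F1 | step 4 | 2-methoxy-4-vinylphenyl pivalate | COc1cc(C=C)ccc1OC(=O)C(C)(C)C
F2 | step 4 | 4-[(1E,3R,4S)-5-[(tert-butyldimethylsilyl)oxy]-4-hydroxy-3-(4-methoxyphenyl)pent-1-en-1-yl]-2-methoxyphenyl pivalate | COc1ccc([C@@H](/C=C/c2ccc(OC(=O)C(C)(C)C)c(OC)c2)[C@H](O)CO[Si](C)(C)C(C)(C)C)cc1
F3 | step 4 | 4-[(2R,3R)-3-[(1R,2S)-3-[(tert-butyldimethylsilyl)oxy]-2-hydroxy-1-(4-methoxyphenyl)propyl]oxiran-2-yl]-2-methoxyphenyl pivalate | COc1ccc([C@@H]([C@H]2O[C@@H]2c3ccc(OC(=O)C(C)(C)C)c(OC)c3)[C@H](O)CO[Si](C)(C)C(C)(C)C)cc1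
F4 | step 4 | 4-[(R)-hydroxy[(2S,3R,4S)-4-hydroxy-3-(4-methoxyphenyl)oxolan-2-yl]methyl]-2-methoxyphenyl pivalate | COc1ccc([C@H]2[C@@H]([C@H](O)c3ccc(OC(=O)C(C)(C)C)c(OC)c3)OC[C@H]2O)cc1
F5 | step 4 | (3S,4R,5S)-5-[(R)-hydroxy(4-hydroxy-3-methoxyphenyl)methyl]-4-(4-methoxyphenyl)oxolan-3-ol | COc1ccc([C@H]2[C@@H]([C@H](O)c3ccc(O)c(OC)c3)OC[C@H]2O)cc1
F6 | step 2 | (2R,3S)-1-[(tert-butyldimethylsilyl)oxy]-3-(4-methoxyphenyl)pent-4-en-2-ol, formed with 4 as the racemate | COc1ccc([C@H](C=C)[C@@H](O)CO[Si](C)(C)C(C)(C)C)cc1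
F7 | step 2 | (2S,3R)-1-[(tert-butyldimethylsilyl)oxy]-3-(4-methoxyphenyl)pent-4-en-2-yl (2S)-2-methoxy-2-phenylacetate | COc1ccc([C@@H](C=C)[C@H](OC(=O)[C@@H](OC)c2ccccc2)CO[Si](C)(C)C(C)(C)C)cc1
F8 | step 2 | (2R,3S)-1-[(tert-butyldimethylsilyl)oxy]-3-(4-methoxyphenyl)pent-4-en-2-yl (2S)-2-methoxy-2-phenylacetate | COc1ccc([C@H](C=C)[C@@H](OC(=O)[C@@H](OC)c2ccccc2)CO[Si](C)(C)C(C)(C)C)cc1
F0 | step 3 | none | none
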